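With the tetrahydrofuran numbered O1, C2–C5, the Cα oxygen and C9 are folded back into a γ-lactone ring O–Cα–C4–C3–C9; the O1–C5 bond is made last by C2–OH displacing a C5 sulfonate. In that lactone the Cα aryl group, C5 (as vinyl) and the C2 carbinol are trans,trans, so the single stereocentre Cα can direct C4, C3 and C2. One operation, addition of (CH2=CH)2CuMgBr to a γ-aryl butenolide followed by a Cp2Zr(Cl)-enolate aldol with silylated 4-hydroxybenzaldehyde, forms C4–C5 and C3–C2 and sets three stereocentres. The precursor, (S)-5-(4-methoxyphenyl)furan-2(5H)-one, comes from asymmetric transfer hydrogenation of a γ-keto ester and selenoxide elimination.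

Key step: step 3

Remarks on the chemistry
- Numbering: O1, C2 (4-hydroxyphenyl), C3 (bears C9H2OAc), C4 (bears the carbinol carbon Cα), C5 (CH2). The target is (2R,3S,4R,αS), with the ring 2,3-trans and 3,4-trans.
- Cα is set by catalytic reduction and not taken from an arylglycine or a mandelic acid. Nitrous acid deamination at a 4-oxygenated benzylic carbon ionises, and an α-silyloxy arylacetaldehyde epimerises readily.
- The (S,S)-TsDPEN ligand is assumed to give the (S)-carbinol, as with simple aryl alkyl ketones. If the opposite sense is found, the (R,R)-ligand is used.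
- The phenol carries TBS and C2–OH carries TES, so pyridine-buffered HF frees C2–OH alone. C5 is sulfonylated while it is the only free hydroxyl.

Step 1
Reactants: 1 methyl 4-(4-methoxyphenyl)-4-oxobutanoate
Product: 3 (5S)-5-(4-methoxyphenyl)dihydrofuran-2(3H)-one, via hydroxy ester 2 (not isolated)
Conditions: RuCl(p-cymene)[(S,S)-TsDPEN] (1 mol %), HCO2H/Et3N (5:2), DMF, 40 °C; then PPTS (cat.), toluene, 60 °C
Reagents that add atoms: none
Why: Noyori asymmetric transfer hydrogenation of the aryl ketone through the Ru–H/N–H six-membered transition state, in which the aryl ring sits under the η6-arene ligand, should set Cα as S, and the γ-hydroxy ester then lactonises by acyl substitution under an acid too weak to ionise the 4-methoxybenzylic C–O bond.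

Step 2
Reactants: 3 (5S)-5-(4-methoxyphenyl)dihydrofuran-2(3H)-one
Product: 7 (5S)-5-(4-methoxyphenyl)furan-2(5H)-one, via Li enolate 4 (not isolated), via selenide 5 (not isolated), via selenoxide 6 (not isolated)
Conditions: LiN(iPr)2, THF, −78 °C; PhSeBr, −78 °C; AcOH; 30% H2O2, CH2Cl2, 0 °C to rt
Reagents that add atoms: none
Why: α-Selenenylation of the lactone enolate followed by oxidation and selenoxide syn-elimination, which can only run toward C4 and, under weakly acidic conditions, should leave the base-sensitive Cα stereocentre untouched.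

Step 3
Reactants: 7 (5S)-5-(4-methoxyphenyl)furan-2(5H)-one; 8 vinylmagnesium bromide; 9 4-(tert-butyldimethylsilyloxy)benzaldehyde
Product: 12 (3R,4S,5S)-3-[(R)-[4-(tert-butyldimethylsilyloxy)phenyl](hydroxy)methyl]-5-(4-methoxyphenyl)-4-vinyldihydrofuran-2(3H)-one, via BrMg enolate 10 (not isolated), via Cp2Zr(Cl) enolate 11 (not isolated)
Conditions: 8 (2.2 equiv), CuBr·SMe2 (1.1 equiv), THF, −78 to −40 °C; 7, −78 °C; Cp2ZrCl2 (1.3 equiv), −78 to −40 °C; 9, −78 °C; aq NH4Cl, −78 °C
Reagents that add atoms: none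
Why: The cuprate (CH2=CH)2CuMgBr transfers a vinyl group to C4 of 7 on the face opposite the Cα aryl group, the resulting enolate 10 is converted by salt metathesis with Cp2ZrCl2 into 11, and 11 adds through C3 to the carbonyl of 9 to give 12 after protonation of the aldolate. The closest known reaction type is the tandem cuprate conjugate addition–aldol trapping of γ-substituted butenolides, joined to the syn-selective aldol addition of Cp2Zr(Cl) enolates. No ring is closed; the two new bonds are C4–C5 and C3–C2. C4 (S) is controlled by the Cα aryl group (anti addition), C3 (R) by the new C4 vinyl group (the aldehyde enters trans to it), and the carbinol C2 (R) by the metal: the ring-locked E-enolate on the Cp2Zr(Cl) fragment should react through a boat-like transition state and give the syn aldol (C2–O syn to C3–C4 in the zigzag C9–C3–C2–aryl), whereas a lithium or magnesium enolate would lean toward the anti adduct through a chair. The step therefore needs 4,5-trans, 3,4-trans and C2/C3-syn selectivity, the first two secured by the single stereocentre of 7 and the third by the Cp2Zr(Cl) fragment. The cuprate is preformed so that no free Grignard reagent remains and everything is kept at or below −40 °C, so that the acidic, benzylic and allylic Cα–H of 7 is not removed and the ionisable Cα–O bond meets no strong Lewis acid.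

Step 4
Reactants: 12 (3R,4S,5S)-3-[(R)-[4-(tert-butyldimethylsilyloxy)phenyl](hydroxy)methyl]-5-(4-methoxyphenyl)-4-vinyldihydrofuran-2(3H)-one
Product: 13 (3R,4S,5S)-3-[(R)-[4-(tert-butyldimethylsilyloxy)phenyl](triethylsilyloxy)methyl]-5-(4-methoxyphenyl)-4-vinyldihydrofuran-2(3H)-one
Conditions: TESCl, imidazole, DMF, 0 °C to rt
Reagents that add atoms: chlorotriethylsilane (TESCl), CC[Si](Cl)(CC)CC
Why: Silylation of the secondary C2 hydroxyl with a silyl chloride and imidazole is mild enough to avoid retro-aldol cleavage, and TES is chosen because it can later be removed without disturbing the aryl TBS ether.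

Step 5
Reactants: 13 (3R,4S,5S)-3-[(R)-[4-(tert-butyldimethylsilyloxy)phenyl](triethylsilyloxy)methyl]-5-(4-methoxyphenyl)-4-vinyldihydrofuran-2(3H)-one
Product: 14 (1S,2S,3S)-3-[(R)-[4-(tert-butyldimethylsilyloxy)phenyl](triethylsilyloxy)methyl]-1-(4-methoxyphenyl)-2-vinylbutane-1,4-diol
Conditions: LiBH4, MeOH (1 equiv), THF, 0 °C to rt
Reagents that add atoms: none
Why: Hydride reduction of the γ-lactone with LiBH4 cleaves the acyl–oxygen bond (C9–O), so the Cα–O bond and all four stereocentres stay intact while both silyl ethers and the alkene are spared.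

Step 6
Reactants: 14 (1S,2S,3S)-3-[(R)-[4-(tert-butyldimethylsilyloxy)phenyl](triethylsilyloxy)methyl]-1-(4-methoxyphenyl)-2-vinylbutane-1,4-diol
Product: 15 (1S,2S,3S)-3-[(R)-[4-(tert-butyldimethylsilyloxy)phenyl](triethylsilyloxy)methyl]-1-(4-methoxyphenyl)-2-vinylbutane-1,4-diyl diacetate
Conditions: Ac2O, pyridine, DMAP (cat.), CH2Cl2, 0 °C to rt
Reagents that add atoms: acetic anhydride, CC(=O)OC(C)=O
Why: DMAP-catalysed acylation of the primary C9 hydroxyl and the secondary benzylic Cα hydroxyl, the only free hydroxyls, runs under basic conditions that do not ionise the 4-methoxybenzylic position.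

Step 7
Reactants: 15 (1S,2S,3S)-3-[(R)-[4-(tert-butyldimethylsilyloxy)phenyl](triethylsilyloxy)methyl]-1-(4-methoxyphenyl)-2-vinylbutane-1,4-diyl diacetate
Product: 17 (1S,2R,3S)-3-[(R)-[4-(tert-butyldimethylsilyloxy)phenyl](triethylsilyloxy)methyl]-2-(hydroxymethyl)-1-(4-methoxyphenyl)butane-1,4-diyl diacetate, via aldehyde 16 (not isolated)
Conditions: O3, CH2Cl2/MeOH, −78 °C (stopped at the first blue tint); then NaBH4, −78 to 0 °C
Reagents that add atoms: ozone, [O-][O+]=O
Why: Ozonolysis with reductive borohydride work-up should work because the terminal alkene reacts with ozone far faster than the two aryl rings and the aldehyde is reduced cold as it is released, before it can epimerise at C4 or lose acetic acid.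

Step 8
Reactants: 17 (1S,2R,3S)-3-[(R)-[4-(tert-butyldimethylsilyloxy)phenyl](triethylsilyloxy)methyl]-2-(hydroxymethyl)-1-(4-methoxyphenyl)butane-1,4-diyl diacetate
Product: 18 (1S,2R,3S)-3-[(R)-[4-(tert-butyldimethylsilyloxy)phenyl](triethylsilyloxy)methyl]-1-(4-methoxyphenyl)-2-[(methylsulfonyloxy)methyl]butane-1,4-diyl diacetate
Conditions: MsCl, Et3N, CH2Cl2, 0 °C
Reagents that add atoms: methanesulfonyl chloride, CS(Cl)(=O)=O
Why: Sulfonylation of the only free hydroxyl, the primary C5–OH, makes C5 electrophilic while the C2 oxygen is still masked, so no selectivity between hydroxyls is required.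

Step 9
Reactants: 18 (1S,2R,3S)-3-[(R)-[4-(tert-butyldimethylsilyloxy)phenyl](triethylsilyloxy)methyl]-1-(4-methoxyphenyl)-2-[(methylsulfonyloxy)methyl]butane-1,4-diyl diacetate
Product: 20 [(2R,3S,4R)-4-[(S)-acetoxy(4-methoxyphenyl)methyl]-2-[4-(tert-butyldimethylsilyloxy)phenyl]tetrahydrofuran-3-yl]methyl acetate, via hydroxy mesylate 19 (not isolated)
Conditions: HF·pyridine, pyridine, THF, 0 °C; then 2,6-lutidine, MeCN, 50 °C
Reagents that add atoms: none
Why: Fluoride desilylation followed by intramolecular Williamson-type etherification: buffered HF removes TES without forming an alkoxide that would invite acetyl migration, and the neutral C2 hydroxyl then displaces the primary mesylate at C5 in a 5-exo-tet SN2 closure that breaks no bond at C2, so the 2,3-trans-3,4-trans ring should result.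

Step 10
Reactants: 20 [(2R,3S,4R)-4-[(S)-acetoxy(4-methoxyphenyl)methyl]-2-[4-(tert-butyldimethylsilyloxy)phenyl]tetrahydrofuran-3-yl]methyl acetate
Product: 21 [(2R,3S,4R)-4-[(S)-acetoxy(4-methoxyphenyl)methyl]-2-(4-hydroxyphenyl)tetrahydrofuran-3-yl]methyl acetate
Conditions: TBAF, AcOH (1:1), THF, 0 °C
Reagents that add atoms: none
Why: Fluoride cleavage of the aryl silyl ether with AcOH-buffered TBAF keeps the medium near neutral, so the two acetates should neither hydrolyse nor migrate.

Compound list
1 | methyl 4-(4-methoxyphenyl)-4-oxobutanoate | COC(=O)CCC(=O)c1ccc(OC)cc1 | starting material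
2 | methyl (4S)-4-hydroxy-4-(4-methoxyphenyl)butanoate | COc1ccc(cc1)[C@@H](O)CCC(=O)OC | intermediate (not isolated)
3 | (5S)-5-(4-methoxyphenyl)dihydrofuran-2(3H)-one | COc1ccc(cc1)[C@H]1OC(=O)CC1 | intermediate
4 | lithium (5S)-5-(4-methoxyphenyl)-4,5-dihydrofuran-2-olate | COc1ccc(cc1)[C@H]1OC(O[Li])=CC1 | intermediate (not isolated)
5 | (5S)-5-(4-methoxyphenyl)-3-(phenylselanyl)dihydrofuran-2(3H)-one (C3 epimers) | COc1ccc(cc1)[C@H]1OC(=O)C([Se]c2ccccc2)C1 | intermediate (not isolated)
6 | (5S)-5-(4-methoxyphenyl)-3-(phenylseleninyl)dihydrofuran-2(3H)-one (C3 and Se epimers) | COc1ccc(cc1)[C@H]1OC(=O)C([Se](=O)c2ccccc2)C1 | intermediate (not isolated)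
7 | (5S)-5-(4-methoxyphenyl)furan-2(5H)-one | COc1ccc(cc1)[C@H]1OC(=O)C=C1 | intermediate (key-step precursor)
8 | vinylmagnesium bromide | C=C[Mg]Br | starting material
9 | 4-(tert-butyldimethylsilyloxy)benzaldehyde | CC(C)(C)[Si](C)(C)Oc1ccc(C=O)cc1 | starting material
10 | bromomagnesium (4S,5S)-5-(4-methoxyphenyl)-4-vinyl-4,5-dihydrofuran-2-olate | COc1ccc(cc1)[C@H]1OC(O[Mg]Br)=C[C@@H]1C=C | intermediate (not isolated)
11 | chlorobis(cyclopentadienyl)zirconium (4S,5S)-5-(4-methoxyphenyl)-4-vinyl-4,5-dihydrofuran-2-olate | COc1ccc(cc1)[C@H]1OC(O[Zr](Cl)(C2C=CC=C2)C2C=CC=C2)=C[C@@H]1C=C | intermediate (not isolated)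
12 | (3R,4S,5S)-3-[(R)-[4-(tert-butyldimethylsilyloxy)phenyl](hydroxy)methyl]-5-(4-methoxyphenyl)-4-vinyldihydrofuran-2(3H)-one | COc1ccc(cc1)[C@H]1OC(=O)[C@@H]([C@@H](O)c2ccc(O[Si](C)(C)C(C)(C)C)cc2)[C@@H]1C=C | intermediate (key-step product)
13 | (3R,4S,5S)-3-[(R)-[4-(tert-butyldimethylsilyloxy)phenyl](triethylsilyloxy)methyl]-5-(4-methoxyphenyl)-4-vinyldihydrofuran-2(3H)-one | COc1ccc(cc1)[C@H]1OC(=O)[C@@H]([C@@H](O[Si](CC)(CC)CC)c2ccc(O[Si](C)(C)C(C)(C)C)cc2)[C@@H]1C=C | intermediate
14 | (1S,2S,3S)-3-[(R)-[4-(tert-butyldimethylsilyloxy)phenyl](triethylsilyloxy)methyl]-1-(4-methoxyphenyl)-2-vinylbutane-1,4-diol | COc1ccc(cc1)[C@@H](O)[C@@H](C=C)[C@@H](CO)[C@@H](O[Si](CC)(CC)CC)c1ccc(O[Si](C)(C)C(C)(C)C)cc1 | intermediate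
15 | (1S,2S,3S)-3-[(R)-[4-(tert-butyldimethylsilyloxy)phenyl](triethylsilyloxy)methyl]-1-(4-methoxyphenyl)-2-vinylbutane-1,4-diyl diacetate | COc1ccc(cc1)[C@@H](OC(C)=O)[C@@H](C=C)[C@@H](COC(C)=O)[C@@H](O[Si](CC)(CC)CC)c1ccc(O[Si](C)(C)C(C)(C)C)cc1 | intermediate
16 | (1S,2S,3S)-3-[(R)-[4-(tert-butyldimethylsilyloxy)phenyl](triethylsilyloxy)methyl]-2-formyl-1-(4-methoxyphenyl)butane-1,4-diyl diacetate | COc1ccc(cc1)[C@@H](OC(C)=O)[C@@H](C=O)[C@@H](COC(C)=O)[C@@H](O[Si](CC)(CC)CC)c1ccc(O[Si](C)(C)C(C)(C)C)cc1 | intermediate (not isolated)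
17 | (1S,2R,3S)-3-[(R)-[4-(tert-butyldimethylsilyloxy)phenyl](triethylsilyloxy)methyl]-2-(hydroxymethyl)-1-(4-methoxyphenyl)butane-1,4-diyl diacetate | COc1ccc(cc1)[C@@H](OC(C)=O)[C@@H](CO)[C@@H](COC(C)=O)[C@@H](O[Si](CC)(CC)CC)c1ccc(O[Si](C)(C)C(C)(C)C)cc1 | intermediate
18 | (1S,2R,3S)-3-[(R)-[4-(tert-butyldimethylsilyloxy)phenyl](triethylsilyloxy)methyl]-1-(4-methoxyphenyl)-2-[(methylsulfonyloxy)methyl]butane-1,4-diyl diacetate | COc1ccc(cc1)[C@@H](OC(C)=O)[C@@H](COS(C)(=O)=O)[C@@H](COC(C)=O)[C@@H](O[Si](CC)(CC)CC)c1ccc(O[Si](C)(C)C(C)(C)C)cc1 | intermediate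
19 | (1S,2R,3S)-3-[(R)-[4-(tert-butyldimethylsilyloxy)phenyl](hydroxy)methyl]-1-(4-methoxyphenyl)-2-[(methylsulfonyloxy)methyl]butane-1,4-diyl diacetate | COc1ccc(cc1)[C@@H](OC(C)=O)[C@@H](COS(C)(=O)=O)[C@@H](COC(C)=O)[C@@H](O)c1ccc(O[Si](C)(C)C(C)(C)C)cc1 | intermediate (not isolated)
20 | [(2R,3S,4R)-4-[(S)-acetoxy(4-methoxyphenyl)methyl]-2-[4-(tert-butyldimethylsilyloxy)phenyl]tetrahydrofuran-3-yl]methyl acetate | COc1ccc([C@@H](OC(C)=O)[C@H]2CO[C@@H](c3ccc(O[Si](C)(C)C(C)(C)C)cc3)[C@@H]2COC(C)=O)cc1 | intermediate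
21 | [(2R,3S,4R)-4-[(S)-acetoxy(4-methoxyphenyl)methyl]-2-(4-hydroxyphenyl)tetrahydrofuran-3-yl]methyl acetate | COc1ccc([C@@H](OC(C)=O)[C@H]2CO[C@@H](c3ccc(O)cc3)[C@@H]2COC(C)=O)cc1 | target

Total step count: 10.
Longest linear sequence: 10 steps, from 1 to 21; 8 and 9 are purchased and enter at step 3.

Steps most likely to fail

Step 3. Exchange of magnesium for zirconium may be incomplete, so that the aldol runs through the chair pathway and the carbinol forms with poor or reversed selectivity. The adduct may also equilibrate by retro-aldol on work-up, and enantiopurity may erode if the Cα proton of the butenolide is removed. The fallback sets out from 7. The cuprate addition is run as before, but the BrMg enolate reacts with 9 directly, without regard to carbinol configuration, to give 12 mixed with its C2 epimer (3R,4S,5S)-3-[(S)-[4-(tert-butyldimethylsilyloxy)phenyl](hydroxy)methyl]-5-(4-methoxyphenyl)-4-vinyldihydrofuran-2(3H)-one F1. Dess–Martin periodinane (CH2Cl2, NaHCO3) should converge both on the keto lactone (3R,4S,5S)-3-[4-(tert-butyldimethylsilyloxy)benzoyl]-5-(4-methoxyphenyl)-4-vinyldihydrofuran-2(3H)-one F2, whose C3 settles trans to the vinyl group. Chelation-controlled reduction with Zn(BH4)2 (Et2O, −78 °C), in which hydride enters the ketone from the C3–H side of the zinc chelate of the two carbonyls, should return the syn alcohol 12, where the route is rejoined. C2 is then set by a ketone reduction and no longer by the aldol.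

Step 9. The C9 acetyl group may migrate onto the freed C2 hydroxyl, closure at the β-branched C5 may be slow, or acid may ionise the electron-rich benzylic C2 and scramble its configuration. Partial loss of the aryl TBS group would be harmless, since it only anticipates step 10. The fallback sets out from 17 and bypasses step 8. Brief treatment with pyridine-buffered HF·pyridine should give the 1,4-diol (1S,2R,3S)-3-[(R)-[4-(tert-butyldimethylsilyloxy)phenyl](hydroxy)methyl]-2-(hydroxymethyl)-1-(4-methoxyphenyl)butane-1,4-diyl diacetate F3. An intramolecular Mitsunobu etherification (PPh3, DIAD, THF, 0 °C) should then activate the less hindered primary C5–OH as its oxyphosphonium salt and let C2–OH close the ring under neutral conditions with retention at C2, which rejoins the route at 20.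

Step 7. Ozone may attack the two electron-rich aryl rings, the β-acetoxy aldehyde 16 may lose acetic acid or epimerise at C4, and the Cα acetyl group may migrate to the new primary alkoxide during borohydride reduction. The fallback sets out from 15. Catalytic OsO4 with N-methylmorpholine N-oxide (acetone/H2O) should give the vicinal diol (1S,2R,3S)-3-[(R)-[4-(tert-butyldimethylsilyloxy)phenyl](triethylsilyloxy)methyl]-2-(1,2-dihydroxyethyl)-1-(4-methoxyphenyl)butane-1,4-diyl diacetate F4 (either epimer at the new carbinol serves). NaIO4 at pH 7 cleaves it to aldehyde 16, and NaBH(OAc)3 in CH2Cl2/AcOH reduces 16 under weakly acidic conditions where neither elimination nor acyl transfer is base-promoted. The route is rejoined at 17.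

Further compounds
F1 | step 3 | (3R,4S,5S)-3-[(S)-[4-(tert-butyldimethylsilyloxy)phenyl](hydroxy)methyl]-5-(4-methoxyphenyl)-4-vinyldihydrofuran-2(3H)-one | COc1ccc(cc1)[C@H]1OC(=O)[C@@H]([C@H](O)c2ccc(O[Si](C)(C)C(C)(C)C)cc2)[C@@H]1C=C
F2 | step 3 | (3R,4S,5S)-3-[4-(tert-butyldimethylsilyloxy)benzoyl]-5-(4-methoxyphenyl)-4-vinyldihydrofuran-2(3H)-one | COc1ccc(cc1)[C@H]1OC(=O)[C@@H](C(=O)c2ccc(O[Si](C)(C)C(C)(C)C)cc2)[C@@H]1C=C
F3 | step 9 | (1S,2R,3S)-3-[(R)-[4-(tert-butyldimethylsilyloxy)phenyl](hydroxy)methyl]-2-(hydroxymethyl)-1-(4-methoxyphenyl)butane-1,4-diyl diacetate | COc1ccc(cc1)[C@@H](OC(C)=O)[C@@H](CO)[C@@H](COC(C)=O)[C@@H](O)c1ccc(O[Si](C)(C)C(C)(C)C)cc1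
F4 | step 7 | (1S,2R,3S)-3-[(R)-[4-(tert-butyldimethylsilyloxy)phenyl](triethylsilyloxy)methyl]-2-(1,2-dihydroxyethyl)-1-(4-methoxyphenyl)butane-1,4-diyl diacetate | COc1ccc(cc1)[C@@H](OC(C)=O)[C@@H](C(O)CO)[C@@H](COC(C)=O)[C@@H](O[Si](CC)(CC)CC)c1ccc(O[Si](C)(C)C(C)(C)C)cc1
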